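Readings and results were generated by integration from invented constants, noise included.

The molecule to follow is the partner, not the starting material: both earlier runs are flat from their first sample, with 37.4% (larch) and 28.0% (cedar) of the starting material unreacted on average.

| setting | larch | cedar | flask |
|---|---|---|---|
| starting material | 0.050 M | 0.050 M | 0.050 M |
| partner | 0.045 M | 0.045 M | 0.0450 M |
| protic impurity | 1 mM | 1 mM | 1.00 mM |
| free catalyst | 0.34 mM | 0.75 mM | 0.50 mM |
| remark | run made earlier | run made earlier |  |
| time |  |  | 2.0 h |

| run | time / min | starting material / % | target / % |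
|---|---|---|---|
| larch | 8.00 | 38.8 | 37.1 |
| larch | 12.0 | 36.6 | 37.6 |
| larch | 20.0 | 37.9 | 35.9 |
| larch | 25.0 | 38.6 | 36.6 |
| larch | 40.0 | 37.1 | 35.1 |
| larch | 60.0 | 36.9 | 37.9 |
| larch | 90.0 | 35.9 | 34.9 |
| cedar | 15.0 | 27.4 | 54.2 |
| cedar | 30.0 | 29.2 | 55.4 |
| cedar | 40.0 | 26.9 | 57.1 |
| cedar | 60.0 | 29.0 | 54.9 |
| cedar | 80.0 | 27.4 | 56.9 |
| cedar | 90.0 | 27.9 | 54.9 |

(readings scatter by 1 percentage point)

- how much of the starting material has reacted by 2.0 h
- how much target there is at 2.0 h, in percent of the starting material charged
- how much over-reaction product there is at 2.0 h, in percent of the starting material charged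

- the numbers in the tables scatter by 1 percentage point (one standard deviation)

1. Budget. Over-reaction product is not read, so it is taken as the balance: 26.2% in larch, 16.5% in cedar. Target averages 36.4% and 55.6%. At one partner per target and two per over-reaction product, the runs used 88.8% and 88.5%. Their mean, 88.6%, is close to the 90.0% charged, so partner is read as the limiting reagent.

2. Fork. Besides the protic impurity, charged at 2.22% of the partner, a partner molecule meets either free catalyst, leading on to target, or target, leading to over-reaction product. The odds are taken to go as [target]/[free catalyst], so with the other charges held, more catalyst should lower the final [over-reaction product]/[target]. It does: 0.718 in larch is more than 0.296 in cedar. The mean of 0.244 mM and 0.222 mM, 0.233 mM, is the fork constant as read from these two runs: that final ratio times the free catalyst charged.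

3. New flask. 2.0 h lies later than any sample, so the plateau is what is asked. The ratio is 0.466. Each target costs one partner and carries that ratio of over-reaction product at two partners each, so target is the budget over 1.93: 45.9%, with 21.4% over-reaction product and 67.3% conversion.

The forecast, with its own fitted selectivity and reasoning “So partner runs out”, gave 68% conversion, 46% target and 22% over-reaction product; the reckoning above stands 0.60 percentage points lower in over-reaction product.

The new flask gives 67.4%, 46.1% and 20.9%.

    starting material + catalyst intermediate A ⇌ catalyst intermediate B (K = 46.0 M⁻¹, k = 4460 M⁻¹ s⁻¹)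
    partner + protic impurity → quenched reagent (k = 13.2 M⁻¹ s⁻¹)
    partner + target → over-reaction product (k = 0.862 M⁻¹ s⁻¹)
    catalyst intermediate C → free catalyst + target (k = 63.9 s⁻¹)
    partner + free catalyst → catalyst intermediate A (k = 129 M⁻¹ s⁻¹)
    catalyst intermediate B ⇌ catalyst intermediate C (K = 0.730, k = 8.27 s⁻¹)
    starting material + catalyst intermediate B → spent catalyst (k = 0.719 M⁻¹ s⁻¹)

Partner stands at 0% of its charge at 2.00 h, and the new flask's own ratio gives a fork constant of 0.226 mM. The neighbouring flask, with 8.5 × 10⁻⁴ M of free catalyst, has a reckoned ratio of 0.274, hence 57.2% target and 15.7% over-reaction product. That neighbouring flask gives 57.9% target and 14.9% over-reaction product.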